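The oak run was the flask in question, followed up to 40.0 s, so I read the answers from it.

| setting | oak | flask |
|---|---|---|
| substrate | 0.34 M | 0.34 M |
| first nucleophile | 0.238 M | 0.238 M |
| second nucleophile | 0.17 M | 0.170 M |
| remark | the very flask that is asked about, followed so far |  |
| time |  | 2.0 min |

- oak (time / s: target / %, substrate / %): 10.0: 7.2, 58.4; 12.0: 8.4, 52.2; 15.0: 9.6, 44.6; 20.0: 10.0, 33.7; 30.0: 11.7, 19.7; 40.0: 12.0, 11.3

(each reading ± 0.3 percentage points)

* time up to 2.0 min at which target stands highest
* the amount of target, in percent of the substrate charged, at that time
* the first time at which target reaches 6.0%, in the same percent, in min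

- the numbers in the tables scatter with a standard deviation of 0.3 percentage points
- a reading or a percentage of target counts all its forms, free or not

I followed one substrate molecule. The clock came from its disappearance: the first reading gave a first-order constant of 0.0538 s⁻¹, and the last reading gave 0.0545 s⁻¹. At 10.0 s, 17.3% of the consumed substrate stood as target; I call this the share, the selectivity of the fork as far as it survives. Was that one reading a fluke? No, because the reading at 15.0 s gave 17.3%. Share and clock put 6.0% of target at 0.132 min, by my own reckoning.

But from 15.0 s to 40.0 s the share of newly consumed substrate was 7.21%. Could spent first nucleophile explain that? At the early share, consuming all the substrate would use 24.7% of its charge, a smaller change than the fall in the share, so I took target to be lost after forming. The last two readings differ by 0.3 percentage points, close to the scatter of 0.3 points, so I named the highest reading, 12.0% at 40.0 s, as my peak, and with doubt.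

The forecast gave 0.68 min, 12.3% and 0.135 min, with the caution: “The maximum is barely defined by the data.”

The flask gave 0.690 min, 12.0% and 0.127 min, so the forecast held within its tolerance.

    substrate → intermediate (k = 0.0540 s⁻¹)
    first nucleophile + intermediate → target (k = 4.80 M⁻¹ s⁻¹)
    second nucleophile + intermediate → other capture product (k = 3.60 M⁻¹ s⁻¹)
    intermediate → solvolysis product (k = 3.00 s⁻¹)
    second nucleophile + target → over-reaction product (k = 0.530 M⁻¹ s⁻¹)
    crystals ⇌ target, rate k6*(cs6 - [target]) while solid is left; crystals form when [target] > cs6 (solubility = 6.50 mM, k = 0.370 s⁻¹)

In this flask, dissolved target had a half-life of 0.13 min by over-reaction alone at the charged concentrations, shorter than the 0.21 min of substrate turning into intermediate. That half-life was also short against the 2.0 min allowed, and target stood at 7.11% by then. The share applied to the substrate consumed by 0.200 min gives 8.25%, where the flask held 7.97%. In the neighbour with 0.95 M of first nucleophile, I scaled the odds, share against the rest, with c(first nucleophile), holding the rivals fixed, and got 0.835, a share of 45.5%. That neighbour reached 37.6% and ended at 34.5%.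

Readings and results were generated by integration for substances that don't exist; noise was put on by code.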